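**Retrosynthetic overview**

1. Locants: ring C1 (C=O), C2=C3, C4 (OMe), C5 (CH2), C6 (quaternary); side chain C7 (CHMe), C8 (CHOH–aryl). The target goes back by O–Si cleavage to 20, and 20 by cutting C6–allyl and the ring bond C5–C6 to the acyclic (Z)-enone tosylate 16.
2. Enabling feature: C6 is the only sp3 α-carbon of the C1 ketone, C5 is a primary carbon next to the oxygen-bearing C4, and the cis C2=C3 bond of the cyclohex-2-enone holds C5 over C6. One flask therefore closes the ring by enolate alkylation (C5–C6) and then allylates the new ring enolate at C6, anti to the C4 methoxy group and to the C8 branch.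
3. 16 comes from aldehyde 7 (C1, C6–C8) and the lithium acetylide of alkyne tosylate 12 (C2–C5) by 1,2-addition, cis-semihydrogenation and oxidation.
4. 7 comes from 3,4-dimethoxybenzaldehyde by (Z)-crotylboration (sets C7 and C8), silylation and hydroboration/oxidation; 12 from (S)-glyceraldehyde acetonide (source of C4) by alkyne homologation, acetonide removal, primary tosylation and O-methylation.
5. Only one ring is formed in the route, the cyclohexenone, in step 12; the aryl ring is bought.

Key step: step 12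

Assumption: the (Z)-crotyldiisopinocampheylborane of the (+)-α-pinene series is taken to add to the Si face of aryl aldehydes, as it does with benzaldehyde; if the opposite sense is found, its enantiomer from (−)-α-pinene is used.

**Route**

Step 1
Reactants: 1 3,4-dimethoxybenzaldehyde
Product: 3 (1S,2R)-1-(3,4-dimethoxyphenyl)-2-methylbut-3-en-1-ol, via borinate ester 2 (not isolated)
Conditions: (Z)-crotyl-B(Ipc)2 of the (+)-α-pinene series (freshly prepared by the standard procedure), THF/Et2O, −78 °C; then NaOH, H2O2, 0 °C to rt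
Reagents that add atoms: (Z)-crotyldiisopinocampheylborane, C/C=C\CB([C@@H]1C[C@@H]2C[C@H]([C@H]1C)C2(C)C)[C@@H]1C[C@@H]2C[C@H]([C@H]1C)C2(C)C
Why: Brown asymmetric crotylboration through a closed chair (Zimmerman–Traxler-type) transition state, in which the (Z)-crotyl geometry places methyl and hydroxyl syn and the isopinocampheyl groups direct attack to the Si face of the aldehyde, should set C8 (S) and C7 (R).

Step 2
Reactants: 3 (1S,2R)-1-(3,4-dimethoxyphenyl)-2-methylbut-3-en-1-ol
Product: 4 tert-butyl{[(1S,2R)-1-(3,4-dimethoxyphenyl)-2-methylbut-3-en-1-yl]oxy}dimethylsilane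
Conditions: TBSOTf, 2,6-lutidine, CH2Cl2, 0 °C
Reagents that add atoms: tert-butyldimethylsilyl triflate, CC(C)(C)[Si](C)(C)OS(=O)(=O)C(F)(F)F
Why: Silyl ether formation with a silyl triflate protects the hindered benzylic alcohol without touching a stereocenter, and the bulky silyloxy group later serves as the large group for acyclic stereocontrol.

Step 3
Reactants: 4 tert-butyl{[(1S,2R)-1-(3,4-dimethoxyphenyl)-2-methylbut-3-en-1-yl]oxy}dimethylsilane
Product: 6 (3R,4S)-4-[(tert-butyldimethylsilyl)oxy]-4-(3,4-dimethoxyphenyl)-3-methylbutan-1-ol, via B-alkyl-9-BBN adduct 5 (not isolated)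
Conditions: 9-BBN, THF, 0 °C to rt; then NaOH, H2O2, 0 °C
Reagents that add atoms: hydrogen peroxide, OO
Why: Hydroboration–oxidation, in which 9-BBN adds to the terminal alkene with anti-Markovnikov regioselectivity and alkaline peroxide turns C–B into C–OH, leaves C7 and C8 untouched.

Step 4
Reactants: 6 (3R,4S)-4-[(tert-butyldimethylsilyl)oxy]-4-(3,4-dimethoxyphenyl)-3-methylbutan-1-ol
Product: 7 (3R,4S)-4-[(tert-butyldimethylsilyl)oxy]-4-(3,4-dimethoxyphenyl)-3-methylbutanal
Conditions: DMP, NaHCO3, CH2Cl2, 0 °C to rt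
Reagents that add atoms: none
Why: Dess–Martin oxidation stops at the aldehyde under buffered conditions, and the nearest stereocenter C7 is β to the carbonyl group and cannot epimerise.

Step 5
Reactants: 8 (S)-2,2-dimethyl-1,3-dioxolane-4-carbaldehyde
Product: 9 (R)-4-ethynyl-2,2-dimethyl-1,3-dioxolane
Conditions: dimethyl (1-diazo-2-oxopropyl)phosphonate, K2CO3, MeOH, 0 °C to rt
Reagents that add atoms: Ohira–Bestmann reagent, CC(=O)C(=[N+]=[N-])P(=O)(OC)OC
Why: Seyferth–Gilbert homologation with the Ohira–Bestmann reagent converts the aldehyde into the terminal alkyne under carbonate conditions mild enough to keep the α-alkoxy stereocenter.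

Step 6
Reactants: 9 (R)-4-ethynyl-2,2-dimethyl-1,3-dioxolane
Product: 10 (R)-but-3-yne-1,2-diol
Conditions: TsOH·H2O (5 mol%), MeOH, rt
Reagents that add atoms: none
Why: Acid-catalysed transacetalisation with methanol removes the isopropylidene group without touching the stereocenter or the alkyne.

Step 7
Reactants: 10 (R)-but-3-yne-1,2-diol
Product: 11 (R)-2-hydroxybut-3-yn-1-yl 4-methylbenzenesulfonate
Conditions: TsCl (1.05 equiv), Et3N, Bu2SnO (2 mol%), CH2Cl2, 0 °C to rt
Reagents that add atoms: 4-toluenesulfonyl chloride, Cc1ccc(cc1)S(Cl)(=O)=O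
Why: Tin-catalysed regioselective sulfonylation through a transient dibutylstannylene acetal activates the primary oxygen, so that only the primary hydroxyl should be tosylated.

Step 8
Reactants: 11 (R)-2-hydroxybut-3-yn-1-yl 4-methylbenzenesulfonate
Product: 12 (R)-2-methoxybut-3-yn-1-yl 4-methylbenzenesulfonate
Conditions: Me3OBF4, 1,8-bis(dimethylamino)naphthalene, CH2Cl2, 0 °C to rt
Reagents that add atoms: trimethyloxonium tetrafluoroborate, C[O+](C)C.F[B-](F)(F)F
Why: O-Methylation with Meerwein's salt and a non-nucleophilic proton scavenger alkylates the secondary hydroxyl without forming the alkoxide, which would close an epoxide by displacing the neighbouring tosylate, and breaks no bond to the stereocenter.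

Step 9
Reactants: 12 (R)-2-methoxybut-3-yn-1-yl 4-methylbenzenesulfonate; 7 (3R,4S)-4-[(tert-butyldimethylsilyl)oxy]-4-(3,4-dimethoxyphenyl)-3-methylbutanal
Product: 14 (2R,7R,8S)-8-[(tert-butyldimethylsilyl)oxy]-8-(3,4-dimethoxyphenyl)-5-hydroxy-2-methoxy-7-methyloct-3-yn-1-yl 4-methylbenzenesulfonate (C5 epimers), via lithium acetylide 13 (not isolated)
Conditions: n-BuLi (1.0 equiv), THF, −78 °C; then 7, −78 to −40 °C; aq. NH4Cl
Reagents that add atoms: none
Why: Deprotonation of the terminal alkyne and 1,2-addition of the lithium acetylide to the aldehyde joins the two fragments at C1–C2, and the new carbinol center may form as a mixture because it is oxidised in step 11.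

Step 10
Reactants: 14 (2R,7R,8S)-8-[(tert-butyldimethylsilyl)oxy]-8-(3,4-dimethoxyphenyl)-5-hydroxy-2-methoxy-7-methyloct-3-yn-1-yl 4-methylbenzenesulfonate
Product: 15 (2R,3Z,7R,8S)-8-[(tert-butyldimethylsilyl)oxy]-8-(3,4-dimethoxyphenyl)-5-hydroxy-2-methoxy-7-methyloct-3-en-1-yl 4-methylbenzenesulfonate (C5 epimers)
Conditions: H2 (1 atm), Pd/CaCO3 poisoned with Pb(OAc)2, quinoline, EtOAc, rt
Reagents that add atoms: none
Why: Lindlar semi-hydrogenation delivers both hydrogen atoms to the same face of the alkyne and should give only the (Z)-alkene needed for ring closure, with tosylate and silyl ether inert.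

Step 11
Reactants: 15 (2R,3Z,7R,8S)-8-[(tert-butyldimethylsilyl)oxy]-8-(3,4-dimethoxyphenyl)-5-hydroxy-2-methoxy-7-methyloct-3-en-1-yl 4-methylbenzenesulfonate
Product: 16 (2R,3Z,7R,8S)-8-[(tert-butyldimethylsilyl)oxy]-8-(3,4-dimethoxyphenyl)-2-methoxy-7-methyl-5-oxooct-3-en-1-yl 4-methylbenzenesulfonate
Conditions: DMP, NaHCO3, CH2Cl2, 0 °C; used at once
Reagents that add atoms: none
Why: Dess–Martin oxidation of the allylic alcohol under bicarbonate buffer should give the enone without acid or base strong enough to isomerise the cis double bond.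

Step 12
Reactants: 16 (2R,3Z,7R,8S)-8-[(tert-butyldimethylsilyl)oxy]-8-(3,4-dimethoxyphenyl)-2-methoxy-7-methyl-5-oxooct-3-en-1-yl 4-methylbenzenesulfonate
Product: 20 (4S,6S)-6-allyl-6-[(1S,2R)-1-[(tert-butyldimethylsilyl)oxy]-1-(3,4-dimethoxyphenyl)propan-2-yl]-4-methoxycyclohex-2-en-1-one, via lithium enolate 17 (not isolated), via cyclised enone 18 (not isolated), via ring enolate 19 (not isolated)
Conditions: LDA (1.1 equiv), THF, −78 °C, then 0 °C; recool to −78 °C, LDA (1.3 equiv); allyl bromide (3 equiv), DMPU, −78 to −20 °C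
Reagents that add atoms: allyl bromide, C=CCBr
Why: LDA removes a proton from C6, the only sp3 α-carbon of the C1 ketone, and on warming the lithium enolate 17 displaces the primary tosylate at C5 in an intramolecular SN2 reaction that closes the cyclohexenone ring in the 6-(enolendo)-exo-tet mode, which the cis C2=C3 bond makes geometrically possible; the closest known reaction types are the cyclisation of kinetic lithium enolates of ω-halo or ω-sulfonyloxy ketones to cyclohexanones and the α′-alkylation of 4-alkoxycyclohex-2-enone enolates. Ketone 18 (both C6–H epimers) is not isolated, since with a hydrogen at C6 it could lose methanol and aromatise, but is converted by the second portion of LDA into the single tetrasubstituted cross-conjugated enolate 19, which allyl bromide C-alkylates in an intermolecular SN2 reaction. The C6 quaternary stereocenter is set in this allylation by two elements acting in the same sense: the electrophile enters trans to the C4 methoxy group across the ring and, with the C7–H eclipsing the enolate C1–O bond to minimise A(1,3) strain, anti to the bulky C8 aryl(silyloxy)methyl group, which should give (6S). The step needs C- and not O-alkylation in the ring closure, which the lithium counter-ion in THF without polar additive favours (DMPU is added only for the allylation), and α′- and not γ-deprotonation, which kinetic conditions with complete enolate formation at −78 °C secure. C4, C7 and C8 are not α to the carbonyl group and are not affected.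

Step 13
Reactants: 20 (4S,6S)-6-allyl-6-[(1S,2R)-1-[(tert-butyldimethylsilyl)oxy]-1-(3,4-dimethoxyphenyl)propan-2-yl]-4-methoxycyclohex-2-en-1-one
Product: 21 (4S,6S)-6-allyl-6-[(1S,2R)-1-(3,4-dimethoxyphenyl)-1-hydroxypropan-2-yl]-4-methoxycyclohex-2-en-1-one
Conditions: HF·pyridine, pyridine, THF, 0 °C to rt
Reagents that add atoms: none
Why: Fluoride-driven cleavage of the silyl ether under pyridine-buffered conditions should free the C8 hydroxyl without ionising the electron-rich benzylic position or touching the enone.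

**Compound list**

1 | 3,4-dimethoxybenzaldehyde | COc1ccc(C=O)cc1OC | starting material
2 | [(1S,2R)-1-(3,4-dimethoxyphenyl)-2-methylbut-3-en-1-yl] bis(isopinocampheyl)borinate | C=C[C@@H](C)[C@H](OB([C@@H]1C[C@@H]2C[C@H]([C@H]1C)C2(C)C)[C@@H]1C[C@@H]2C[C@H]([C@H]1C)C2(C)C)c1ccc(OC)c(OC)c1 | intermediate
3 | (1S,2R)-1-(3,4-dimethoxyphenyl)-2-methylbut-3-en-1-ol | C=C[C@@H](C)[C@H](O)c1ccc(OC)c(OC)c1 | intermediate
4 | tert-butyl{[(1S,2R)-1-(3,4-dimethoxyphenyl)-2-methylbut-3-en-1-yl]oxy}dimethylsilane | C=C[C@@H](C)[C@H](O[Si](C)(C)C(C)(C)C)c1ccc(OC)c(OC)c1 | intermediate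
5 | 9-[(3R,4S)-4-[(tert-butyldimethylsilyl)oxy]-4-(3,4-dimethoxyphenyl)-3-methylbutyl]-9-borabicyclo[3.3.1]nonane | C1CCC2CCCC1B2CC[C@@H](C)[C@H](O[Si](C)(C)C(C)(C)C)c1ccc(OC)c(OC)c1 | intermediate
6 | (3R,4S)-4-[(tert-butyldimethylsilyl)oxy]-4-(3,4-dimethoxyphenyl)-3-methylbutan-1-ol | OCC[C@@H](C)[C@H](O[Si](C)(C)C(C)(C)C)c1ccc(OC)c(OC)c1 | intermediate
7 | (3R,4S)-4-[(tert-butyldimethylsilyl)oxy]-4-(3,4-dimethoxyphenyl)-3-methylbutanal | O=CC[C@@H](C)[C@H](O[Si](C)(C)C(C)(C)C)c1ccc(OC)c(OC)c1 | intermediate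
8 | (S)-2,2-dimethyl-1,3-dioxolane-4-carbaldehyde | O=C[C@@H]1COC(C)(C)O1 | starting material
9 | (R)-4-ethynyl-2,2-dimethyl-1,3-dioxolane | C#C[C@@H]1COC(C)(C)O1 | intermediate
10 | (R)-but-3-yne-1,2-diol | OC[C@H](O)C#C | intermediate
11 | (R)-2-hydroxybut-3-yn-1-yl 4-methylbenzenesulfonate | Cc1ccc(cc1)S(=O)(=O)OC[C@H](O)C#C | intermediate
12 | (R)-2-methoxybut-3-yn-1-yl 4-methylbenzenesulfonate | Cc1ccc(cc1)S(=O)(=O)OC[C@H](OC)C#C | intermediate
13 | lithium acetylide of 12 | [Li]C#C[C@@H](OC)COS(=O)(=O)c1ccc(C)cc1 | intermediate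
14 | (2R,7R,8S)-8-[(tert-butyldimethylsilyl)oxy]-8-(3,4-dimethoxyphenyl)-5-hydroxy-2-methoxy-7-methyloct-3-yn-1-yl 4-methylbenzenesulfonate (C5 epimers) | Cc1ccc(cc1)S(=O)(=O)OC[C@H](OC)C#CC(O)C[C@@H](C)[C@H](O[Si](C)(C)C(C)(C)C)c1ccc(OC)c(OC)c1 | intermediate
15 | (2R,3Z,7R,8S)-8-[(tert-butyldimethylsilyl)oxy]-8-(3,4-dimethoxyphenyl)-5-hydroxy-2-methoxy-7-methyloct-3-en-1-yl 4-methylbenzenesulfonate (C5 epimers) | Cc1ccc(cc1)S(=O)(=O)OC[C@H](OC)/C=C\C(O)C[C@@H](C)[C@H](O[Si](C)(C)C(C)(C)C)c1ccc(OC)c(OC)c1 | intermediate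
16 | (2R,3Z,7R,8S)-8-[(tert-butyldimethylsilyl)oxy]-8-(3,4-dimethoxyphenyl)-2-methoxy-7-methyl-5-oxooct-3-en-1-yl 4-methylbenzenesulfonate | Cc1ccc(cc1)S(=O)(=O)OC[C@H](OC)/C=C\C(=O)C[C@@H](C)[C@H](O[Si](C)(C)C(C)(C)C)c1ccc(OC)c(OC)c1 | intermediate
17 | lithium C6 enolate of 16 (enolate geometry open) | Cc1ccc(cc1)S(=O)(=O)OC[C@H](OC)/C=C\C(O[Li])=C[C@@H](C)[C@H](O[Si](C)(C)C(C)(C)C)c1ccc(OC)c(OC)c1 | intermediate
18 | (4S)-6-[(1S,2R)-1-[(tert-butyldimethylsilyl)oxy]-1-(3,4-dimethoxyphenyl)propan-2-yl]-4-methoxycyclohex-2-en-1-one (C6 epimers) | C1([C@@H](C)[C@H](O[Si](C)(C)C(C)(C)C)c2ccc(OC)c(OC)c2)C[C@H](OC)C=CC1=O | intermediate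
19 | lithium C1,C6 enolate of 18 | [Li]OC1=C([C@@H](C)[C@H](O[Si](C)(C)C(C)(C)C)c2ccc(OC)c(OC)c2)C[C@H](OC)C=C1 | intermediate
20 | (4S,6S)-6-allyl-6-[(1S,2R)-1-[(tert-butyldimethylsilyl)oxy]-1-(3,4-dimethoxyphenyl)propan-2-yl]-4-methoxycyclohex-2-en-1-one | C=CC[C@@]1([C@@H](C)[C@H](O[Si](C)(C)C(C)(C)C)c2ccc(OC)c(OC)c2)C[C@H](OC)C=CC1=O | intermediate
21 | (4S,6S)-6-allyl-6-[(1S,2R)-1-(3,4-dimethoxyphenyl)-1-hydroxypropan-2-yl]-4-methoxycyclohex-2-en-1-one | C=CC[C@@]1([C@@H](C)[C@H](O)c2ccc(OC)c(OC)c2)C[C@H](OC)C=CC1=O | target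

**Count and risks**

Total step count: 13. Longest linear sequence: 9 steps (steps 1–4 and 9–13 from 1; the branch from 8 through steps 5–8 and 9–13 is equally long).

Steps most likely to fail:

1. Step 12. What may go wrong: closure of enolate 17 through oxygen instead of carbon (O-alkylation by the tosylate to a six-membered dienyl ether); internal proton transfer from C4 to the enolate followed by loss of tosylate; or allylation of 19 from the wrong face. Fallback: the C5–C6 bond is made intermolecularly with a carbon-only nucleophile and the ring is closed at C2=C3 by metathesis. It sets out from 7, with 12 as the source of the four-carbon unit, and comes back at 18. Lindlar semi-hydrogenation of 12 should give (R)-2-methoxybut-3-en-1-yl 4-methylbenzenesulfonate F1, and NaI in acetone (R)-4-iodo-3-methoxybut-1-ene F2. Aldehyde 7 and 1,1-dimethylhydrazine give the (E)-N,N-dimethylhydrazone F3, whose lithium aza-enolate (LDA, THF, 0 °C) is alkylated at C6 by F2 to the alkylated hydrazone F4. Aqueous CuCl2 releases the α-branched aldehyde F5, vinylmagnesium bromide gives the dienol F6, and second-generation Grubbs catalyst (CH2Cl2, 40 °C) closes the ring to the cyclohexenol F7. Dess–Martin oxidation gives 18, which is now isolated and then deprotonated with LDA and allylated as in the second stage of step 12 to reach 20.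

2. Step 11. What may go wrong: cis-to-trans isomerisation of the enone during oxidation or work-up, or displacement of the tosylate by the C1 hydroxyl of 15 before it is oxidised. Fallback: the order of the redox events is changed so that the cis alkene is created last and 15 is never formed. It sets out from 14 and comes back at 16. Dess–Martin oxidation of 14 gives the ynone (2R,7R,8S)-8-[(tert-butyldimethylsilyl)oxy]-8-(3,4-dimethoxyphenyl)-2-methoxy-7-methyl-5-oxooct-3-yn-1-yl 4-methylbenzenesulfonate F8, and Lindlar semi-hydrogenation of F8 gives 16, which is filtered and taken directly into step 12.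

3. Step 1. What may go wrong: erosion of enantio- or diastereoselectivity through geometric scrambling of the crotylborane or an unselective background addition to the electron-rich aldehyde. Fallback: auxiliary-controlled Evans syn-aldol reaction followed by methylenation. It sets out from 1 and comes back at 4. (S)-4-Benzyl-3-propionyloxazolidin-2-one (Bu2BOTf, iPr2NEt, then 1) should give the syn-aldol adduct F9, and TBSOTf/2,6-lutidine the silyl ether F10. LiBH4 removes the auxiliary to give the primary alcohol F11, Dess–Martin oxidation gives the aldehyde F12, and Wittig methylenation (Ph3P=CH2, THF, −78 to 0 °C) gives 4.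

Further compounds
F1 | step 12 | (R)-2-methoxybut-3-en-1-yl 4-methylbenzenesulfonate | Cc1ccc(cc1)S(=O)(=O)OC[C@H](OC)C=C
F2 | step 12 | (R)-4-iodo-3-methoxybut-1-ene | IC[C@H](OC)C=C
F3 | step 12 | (E)-2-[(3R,4S)-4-[(tert-butyldimethylsilyl)oxy]-4-(3,4-dimethoxyphenyl)-3-methylbutylidene]-1,1-dimethylhydrazine | CN(C)/N=C/C[C@@H](C)[C@H](O[Si](C)(C)C(C)(C)C)c1ccc(OC)c(OC)c1
F4 | step 12 | (E)-N,N-dimethylhydrazone of F5 (C2 epimers) | CN(C)/N=C/C(C[C@H](OC)C=C)[C@@H](C)[C@H](O[Si](C)(C)C(C)(C)C)c1ccc(OC)c(OC)c1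
F5 | step 12 | (3R,4S)-4-[(tert-butyldimethylsilyl)oxy]-4-(3,4-dimethoxyphenyl)-2-[(2S)-2-methoxybut-3-en-1-yl]-3-methylbutanal (C2 epimers) | O=CC(C[C@H](OC)C=C)[C@@H](C)[C@H](O[Si](C)(C)C(C)(C)C)c1ccc(OC)c(OC)c1
F6 | step 12 | (5R,6S)-6-[(tert-butyldimethylsilyl)oxy]-6-(3,4-dimethoxyphenyl)-4-[(2S)-2-methoxybut-3-en-1-yl]-5-methylhex-1-en-3-ol (C3 and C4 epimers) | C=CC(O)C(C[C@H](OC)C=C)[C@@H](C)[C@H](O[Si](C)(C)C(C)(C)C)c1ccc(OC)c(OC)c1
F7 | step 12 | (4S)-6-[(1S,2R)-1-[(tert-butyldimethylsilyl)oxy]-1-(3,4-dimethoxyphenyl)propan-2-yl]-4-methoxycyclohex-2-en-1-ol (C1 and C6 epimers) | OC1C=C[C@@H](OC)CC1[C@@H](C)[C@H](O[Si](C)(C)C(C)(C)C)c1ccc(OC)c(OC)c1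
F8 | step 11 | (2R,7R,8S)-8-[(tert-butyldimethylsilyl)oxy]-8-(3,4-dimethoxyphenyl)-2-methoxy-7-methyl-5-oxooct-3-yn-1-yl 4-methylbenzenesulfonate | Cc1ccc(cc1)S(=O)(=O)OC[C@H](OC)C#CC(=O)C[C@@H](C)[C@H](O[Si](C)(C)C(C)(C)C)c1ccc(OC)c(OC)c1
F9 | step 1 | (S)-4-benzyl-3-[(2S,3S)-3-(3,4-dimethoxyphenyl)-3-hydroxy-2-methylpropanoyl]oxazolidin-2-one | O=C([C@@H](C)[C@H](O)c1ccc(OC)c(OC)c1)N1[C@@H](Cc2ccccc2)COC1=O
F10 | step 1 | (S)-4-benzyl-3-[(2S,3S)-3-[(tert-butyldimethylsilyl)oxy]-3-(3,4-dimethoxyphenyl)-2-methylpropanoyl]oxazolidin-2-one | O=C([C@@H](C)[C@H](O[Si](C)(C)C(C)(C)C)c1ccc(OC)c(OC)c1)N1[C@@H](Cc2ccccc2)COC1=O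
F11 | step 1 | (2R,3S)-3-[(tert-butyldimethylsilyl)oxy]-3-(3,4-dimethoxyphenyl)-2-methylpropan-1-ol | OC[C@@H](C)[C@H](O[Si](C)(C)C(C)(C)C)c1ccc(OC)c(OC)c1
F12 | step 1 | (2S,3S)-3-[(tert-butyldimethylsilyl)oxy]-3-(3,4-dimethoxyphenyl)-2-methylpropanal | O=C[C@@H](C)[C@H](O[Si](C)(C)C(C)(C)C)c1ccc(OC)c(OC)c1
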